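Over 8.0 h the mono adduct can be lost in more than one way, and the west run shows you the slow one.

all flasks: starting material 0.078 M
- west: partner 0.74 equiv; run made earlier
- east: partner 4.8 equiv; run made earlier
- Tuesday's: partner 0.500 equiv; time 8.0 h
- Wednesday's: partner 2.00 equiv; time 8.0 h
- Monday's: partner 4.00 equiv; time 8.0 h

- west (time / h: mono adduct / %, starting material / %): 0.667: 23.0, 54.2; 1.00: 21.2, 49.9; 2.00: 18.0, 52.1; 3.00: 14.9, 52.0; 5.00: 11.6, 49.7; 8.00: 8.0, 50.3
- east (time / h: mono adduct / %, starting material / %): 0.500: 0, 1.5; 1.50: 0, 0; 3.00: 0.4, 0.1; 4.00: 1.6, 0; 6.00: 0, 0.7; 8.00: 0, 0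

(scatter of a reading: 1 percentage point)



- mono adduct at the end, in percent of the starting material charged, for each flask in turn (Tuesday's, Wednesday's, Monday's)

In the west run the starting material reads 49.9% after 1.00 h and 50.3% after 8.00 h, level within the scatter, yet the mono adduct falls from 23.0% at 0.667 h to 8.0%. Suppose this fall is first order, with M the mono adduct and k its loss constant. Integrating dM/dt = −kM multiplies M by exp(−kt), and these readings give k = 0.144 h⁻¹. Now fold k and the run time t together into the loss number N = kt, which counts the e-foldings of loss that fit into the run: 1.15. At this N, exp(−N) leaves about a third.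

I assume that in Tuesday's flask the partner is the limiting reagent and that the mono adduct starts its slow fall from about the west reading of 23.0%, which gives 7.28%. Is one number enough? It is not: in the east run, with 4.8 equiv, mono adduct reads 0% at 8.00 h, not a third of anything. So I apply N where the starting material has stopped falling, as in the west run, and I give no figure for Wednesday's flask from it.

The forecast gives 7.5%, 1% and 0%, its Tuesday figure being slightly higher than mine, with Wednesday's “leaving only a small kinetic tail”.

The flasks give 8.25%, 3.43% and <0.001%, within the forecast's tolerance.

    starting material + partner → mono adduct (k = 0.126 M⁻¹ s⁻¹)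
    partner + mono adduct → bis adduct (k = 0.268 M⁻¹ s⁻¹)
    partner + bis adduct → triple product (k = 0.0415 M⁻¹ s⁻¹)
    partner + triple product → tetra adduct (k = 0.0757 M⁻¹ s⁻¹)
    mono adduct ⇌ isomer of the product (K = 8.93, k = 3.80 × 10⁻⁵ s⁻¹)

At 0.0145 h in Tuesday's flask, the forward step from mono adduct to its isomer runs at 0.0064 of the rate of the step to bis adduct, and the half-life of mono adduct by the step to bis adduct, 1.9 min at that moment, is shorter than 8.0 h. But Tuesday's partner stands at 0% of its charge after 4.00 h, and bis adduct reads 12.7% then and 12.7% after 8.00 h. Tuesday's mono adduct reads 13.3% after 4.00 h, and N scaled to the equal stretch that follows leaves 7.48%, against 8.25%. Wednesday's mono adduct reads 5.50% after 4.00 h, and the same step leaves 3.09%, against 3.43%.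

The numbers in the tables were generated by integration from invented constants, noise included.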